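**Assumption:** (R)-3-buten-2-ol and 3-(4-hydroxy-3,5-dimethoxyphenyl)propanoic acid (dihydrosinapic acid) are purchased. The acid is also available by H2/Pd-C reduction of sinapic acid.

## Retrosynthetic overview
- The tetrahydrofuran ring is formed last, by oxidative 5-exo cycloetherification of (8R,8'R)-5,5'-dimethoxysecoisolariciresinol. This diol is C2-symmetric, so oxidation at either benzylic CH gives the same product. C7 is set trans to C8 by the existing centers.
- The diol comes from an Ireland–Claisen [3,3] rearrangement that forms the C8–C8' bond. The substrate is the ester of a (3-arylpropanoic acid) with (R)-(E)-5-aryl-pent-3-en-2-ol. Chirality transfer through a chair transition state sets C8 and C8' together.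
- The vinyl group becomes CH2OH by ozonolysis and reduction, and the CO2H becomes CH2OH by LiAlH4.
- The allylic alcohol comes from cross-metathesis of (R)-3-buten-2-ol (the chiral starting material) with benzyl-protected 4-allylsyringol. The acid half comes from dihydrosinapic acid. The aryl rings are pre-formed, so the only ring formed in the sequence is the THF.

## Route

**Step 1**
Reactants: 1, 4-allyl-2,6-dimethoxyphenol
Product: 2, 2-(benzyloxy)-1,3-dimethoxy-5-allylbenzene
Conditions: BnBr, K2CO3, DMF, rt
Reagents that add atoms: benzyl bromide, BrCc1ccccc1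
Why: Williamson O-benzylation protects the phenol against the strong base in step 6; no stereocenter is involved.

**Step 2**
Reactants: 2; 3, (R)-but-3-en-2-ol
Product: 4, (2R,3E)-5-[4-(benzyloxy)-3,5-dimethoxyphenyl]pent-3-en-2-ol
Conditions: Grubbs II (5 mol%), 1,4-benzoquinone (10 mol%), 3 equiv 3, CH2Cl2, 40 °C
Reagents that add atoms: none
Why: Olefin cross-metathesis with excess volatile partner 3 favors the E cross-product. The carbinol stereocenter is untouched and becomes the source of all chirality.

**Step 3**
Reactants: 5, 3-(4-hydroxy-3,5-dimethoxyphenyl)propanoic acid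
Product: 6, benzyl 3-[4-(benzyloxy)-3,5-dimethoxyphenyl]propanoate
Conditions: BnBr (2.3 equiv), K2CO3, DMF, rt
Reagents that add atoms: benzyl bromide, BrCc1ccccc1
Why: Double O-alkylation (phenol and carboxylate) protects the phenol; no stereocenter is involved.

**Step 4**
Reactants: 6
Product: 7, 3-[4-(benzyloxy)-3,5-dimethoxyphenyl]propanoic acid
Conditions: LiOH, THF/MeOH/H2O, rt; then 1 M HCl
Reagents that add atoms: none
Why: Saponification cleaves the benzyl ester; the aryl benzyl ether is stable to hydroxide.

**Step 5**
Reactants: 4; 7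
Product: 8, (2R,3E)-5-aryl-pent-3-en-2-yl 3-(4-benzyloxy-3,5-dimethoxyphenyl)propanoate
Conditions: EDC·HCl, DMAP, CH2Cl2, 0 °C to rt
Reagents that add atoms: none
Why: Steglich esterification does not touch the carbinol stereocenter, because the C–O bond is not broken.

**Step 6**
Reactants: 8
Product: 9, (2R,3S,4E)-2,3-bis[(4-benzyloxy-3,5-dimethoxyphenyl)methyl]hex-4-enoic acid
Conditions: LDA, THF/HMPA (4:1), –78 °C; TBSCl; –78 °C to rt; then aq. HCl
Reagents that add atoms: none (the TBS group is removed in the workup)
Why: Ireland–Claisen [3,3] rearrangement. The HMPA-derived Z(O)-enolate, giving a silyl ketene acetal with the CH2Ar group cis to OSi, reacts with the E-alkene through a chair transition state with both aryl-bearing substituents equatorial. This sets the two new C–C stereocenters syn to each other, and the (R)-carbinol fixes their absolute configuration.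

**Step 7**
Reactants: 9
Product: 10, (2R,3S,4E)-2,3-bis[(4-benzyloxy-3,5-dimethoxyphenyl)methyl]hex-4-en-1-ol
Conditions: LiAlH4, THF, 0 °C to rt
Reagents that add atoms: none
Why: Hydride reduction of the acid to the primary alcohol leaves the alkene and benzyl ethers intact. The α-stereocenter is not epimerized because it is reduced as the carboxylate or aldehyde-level intermediate under non-enolizing conditions.

**Step 8**
Reactants: 10
Product: 11, (2R,3R)-2,3-bis[(4-benzyloxy-3,5-dimethoxyphenyl)methyl]butane-1,4-diol
Conditions: O3, CH2Cl2/MeOH, –78 °C (color-titrated); then NaBH4, 0 °C to rt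
Reagents that add atoms: ozone, O=[O+][O-] (its oxygen ends up in the new CH2OH)
Why: Ozonolysis with reductive workup converts the propenyl group to CH2OH. The intermediate γ-hydroxy aldehyde sits largely as its lactol, which protects the α-center from epimerization. The C2-symmetric (R,R)-diol results.

**Step 9**
Reactants: 11
Product: 12, (2R,3R)-2,3-bis[(4-hydroxy-3,5-dimethoxyphenyl)methyl]butane-1,4-diol ((–)-5,5'-dimethoxysecoisolariciresinol)
Conditions: H2 (1 atm), 10% Pd/C, EtOAc/MeOH, rt
Reagents that add atoms: none
Why: Hydrogenolysis of the aryl benzyl ethers. No alkene or benzylic ether remains that could be reduced.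

**Step 10**
Reactants: 12
Product: 13, (+)-(7S,8R,8'R)-5,5'-dimethoxylariciresinol (target)
Conditions: DDQ (1.0 equiv), anhydrous CH2Cl2 (dilute), 4 Å MS, 0 °C to rt
Reagents that add atoms: none
Why: Oxidative cycloetherification. DDQ abstracts the benzylic hydride para to the free phenol, giving a p-quinone methide. The C9'-OH then adds 5-exo-trig (1,6-conjugate addition) to C7. The addition is reversible under the mildly acidic conditions, so it gives the 7,8-trans THF (7S), and C8 and C8' are not disturbed.

## Compound list
1 | 4-allyl-2,6-dimethoxyphenol | COc1cc(CC=C)cc(OC)c1O | starting material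
2 | 2-(benzyloxy)-1,3-dimethoxy-5-allylbenzene | COc1cc(CC=C)cc(OC)c1OCc1ccccc1 | intermediate
3 | (R)-but-3-en-2-ol | C[C@@H](O)C=C | starting material
4 | (2R,3E)-5-[4-(benzyloxy)-3,5-dimethoxyphenyl]pent-3-en-2-ol | C[C@@H](O)/C=C/Cc1cc(OC)c(OCc2ccccc2)c(OC)c1 | intermediate
5 | 3-(4-hydroxy-3,5-dimethoxyphenyl)propanoic acid | COc1cc(CCC(=O)O)cc(OC)c1O | starting material
6 | benzyl 3-[4-(benzyloxy)-3,5-dimethoxyphenyl]propanoate | COc1cc(CCC(=O)OCc2ccccc2)cc(OC)c1OCc1ccccc1 | intermediate
7 | 3-[4-(benzyloxy)-3,5-dimethoxyphenyl]propanoic acid | COc1cc(CCC(=O)O)cc(OC)c1OCc1ccccc1 | intermediate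
8 | (2R,3E)-5-aryl-pent-3-en-2-yl 3-(4-benzyloxy-3,5-dimethoxyphenyl)propanoate | C[C@@H](OC(=O)CCc1cc(OC)c(OCc2ccccc2)c(OC)c1)/C=C/Cc1cc(OC)c(OCc2ccccc2)c(OC)c1 | intermediate
9 | (2R,3S,4E)-2,3-bis(aryl-methyl)hex-4-enoic acid (aryl = 4-benzyloxy-3,5-dimethoxyphenyl) | C/C=C/[C@H](Cc1cc(OC)c(OCc2ccccc2)c(OC)c1)[C@@H](Cc1cc(OC)c(OCc2ccccc2)c(OC)c1)C(=O)O | intermediate
10 | (2R,3S,4E)-2,3-bis(aryl-methyl)hex-4-en-1-ol | C/C=C/[C@H](Cc1cc(OC)c(OCc2ccccc2)c(OC)c1)[C@@H](Cc1cc(OC)c(OCc2ccccc2)c(OC)c1)CO | intermediate
11 | (2R,3R)-2,3-bis(4-benzyloxy-3,5-dimethoxybenzyl)butane-1,4-diol | OC[C@H](Cc1cc(OC)c(OCc2ccccc2)c(OC)c1)[C@@H](Cc1cc(OC)c(OCc2ccccc2)c(OC)c1)CO | intermediate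
12 | (2R,3R)-2,3-bis(4-hydroxy-3,5-dimethoxybenzyl)butane-1,4-diol | OC[C@H](Cc1cc(OC)c(O)c(OC)c1)[C@@H](Cc1cc(OC)c(O)c(OC)c1)CO | intermediate
13 | (+)-(7S,8R,8'R)-5,5'-dimethoxylariciresinol | COc1cc(C[C@H]2CO[C@H](c3cc(OC)c(O)c(OC)c3)[C@H]2CO)cc(OC)c1O | target

## Step count
- Total steps: 10.
- Longest linear sequence: 8 steps (1 → 2 → 4 → 8 → 9 → 10 → 11 → 12 → 13, i.e. steps 1, 2, 5, 6, 7, 8, 9, 10). The acid half (5 → 6 → 7) is a parallel 2-step branch.

## Three steps most likely to fail
1. **Step 10, DDQ cycloetherification.** Over-oxidation, elimination to the 7,8-alkene, or a poor 7,8-trans ratio are possible. Fallback: from dibenzyl diol 11, oxidize the benzylic position with DDQ in wet dioxane to the 7-hydroxy diol. Then close the ring by TsOH-mediated SN1 cyclodehydration (thermodynamically trans), then H2/Pd-C.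
2. **Step 6, Ireland–Claisen diastereoselectivity.** The Z(O)-enolate ratio may be modest, or a boat transition state may compete. Fallback: prepare the (Z)-allylic alcohol (via the alkynol and Lindlar reduction) and use the standard LDA/THF enolate. This is the other syn-selective pairing of alkene and enolate geometry.
3. **Step 2, cross-metathesis.** Ru–H isomerization of the allylarene, homodimerization, or poor E/Z selectivity are possible. Fallback: build alcohol 4 from ethyl (R)-lactate. Protect as the TBS ether, reduce with DIBAL to the aldehyde, then do an E-selective Julia–Kocienski olefination with 2-arylethyl phenyltetrazolyl sulfone, and deprotect.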